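**Retrosynthetic overview**
- Target 6 is cut at its two biaryl C–C bonds (C2 and C4 of the central ring) by a twofold Suzuki–Miyaura disconnection into dibromide 4 and two molecules of boronate 5, which is made in the flask from bromide 3.
- 3 and 4 both come from one monomer, 8-methoxynaphthalen-1-ol 2, by para-bromination and by ortho,para-dibromination.
- Key disconnection: the C8–OCH3 bond of 2, leading back to naphthalen-1-ol 1 and methanol through a new hydroxyl-directed peri-C–H methoxylation. This single C–O bond formation creates the 1-hydroxy-8-methoxy pattern of all three naphthalene units.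
- No ring is built; the three naphthalene bicycles come intact from 1. Order of events: C–O bond, then C–Br bonds, then the two C–C bonds.

Assumption: the target SMILES has no stereocentre and no stereodescriptor, and its two biaryl axes carry only H/OH ortho substituents, so they are taken as configurationally unfixed and the compound is made exactly as drawn.

Compounds are numbered in the order of the forward route.

**Step 1**
Reactants: 1 naphthalen-1-ol
Product: 2 8-methoxynaphthalen-1-ol
Conditions: [Cp*RhCl2]2 (2.5 mol %), AgSbF6 (10 mol %), CsOPiv (30 mol %), Cu(OAc)2 (2.2 equiv), MeOH (10 equiv), t-AmOH, 70 °C, N2, 16 h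
Reagents that add atoms: methanol, CO
Why: Proposed new method: hydroxyl-directed peri-C–H methoxylation, reasoned as follows: the naphtholate of 1 binds cationic Cp*Rh (trivalent rhodium), pivalate-assisted concerted metalation–deprotonation can only occur at C8 because this alone closes a five-membered O,C-rhodacycle (C2 would need a four-membered one), methanol then enters as Rh–OMe, and one-electron oxidation by Cu(OAc)2 to tetravalent rhodium induces C8–OMe reductive elimination before a second Cu(OAc)2 regenerates the catalyst; the closest known reaction type is the [Cp*RhCl2]2/Cu(OAc)2 oxidative peri-C–H/O–H annulation of free 1-naphthols with alkynes (same rhodacycle, same oxidant, C–O reductive elimination as the closing event), combined with chelate-directed C–H alkoxylation by alcohols known at palladium, cobalt and copper; no stereocentre is formed.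

**Step 2**
Reactants: 2 8-methoxynaphthalen-1-ol
Product: 3 4-bromo-8-methoxynaphthalen-1-ol
Conditions: NBS (1.0 equiv), MeCN, −20 → 0 °C, dark
Reagents that add atoms: N-bromosuccinimide, O=C1CCC(=O)N1Br
Why: Electrophilic aromatic bromination goes para to the free hydroxyl, the strongest activator, as it does for naphthalen-1-ol itself under NBS/MeCN; no stereocentre is formed.

**Step 3**
Reactants: 2 8-methoxynaphthalen-1-ol
Product: 4 2,4-dibromo-8-methoxynaphthalen-1-ol
Conditions: NBS (2.05 equiv), MeCN, 0 °C → rt
Reagents that add atoms: N-bromosuccinimide, O=C1CCC(=O)N1Br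
Why: Twofold electrophilic aromatic bromination fills the para and ortho positions of the hydroxyl-bearing ring, which is more activated than the methoxy ring (whose para site C5 is also shielded by the peri bromine once C4 is substituted); no stereocentre is formed.

**Step 4**
Reactants: 3 4-bromo-8-methoxynaphthalen-1-ol (2.4 equiv); 4 2,4-dibromo-8-methoxynaphthalen-1-ol (1.0 equiv)
Product: 6 2,4-bis(4-hydroxy-5-methoxynaphthalen-1-yl)-8-methoxynaphthalen-1-ol, via pinacol boronate 5 (not isolated)
Conditions: 3, B2pin2 (2.4 equiv), Pd(OAc)2 (5 mol %), SPhos (10 mol %), KOAc (7 equiv), 1,4-dioxane, 90 °C, Ar; then 4, aq. K3PO4 (8 equiv), 95 °C; degassed NH4Cl work-up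
Reagents that add atoms: bis(pinacolato)diboron, CC1(C)OB(OC1(C)C)B1OC(C)(C)C(C)(C)O1 (its boryl group is carried by 5 and leaves again in the coupling)
Why: Miyaura borylation of 3 followed in the same flask by a twofold Suzuki–Miyaura cross-coupling with 4, using SPhos-ligated palladium, which tolerates free phenols and the hindered ortho C2–Br site; the two new biaryl axes are formed without stereocontrol because the target has no fixed stereochemical element.

**Compound list**
1 | naphthalen-1-ol | Oc1cccc2ccccc12 | starting material
2 | 8-methoxynaphthalen-1-ol | COc1cccc2cccc(O)c12 | intermediate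
3 | 4-bromo-8-methoxynaphthalen-1-ol | COc1cccc2c(Br)ccc(O)c12 | intermediate
4 | 2,4-dibromo-8-methoxynaphthalen-1-ol | COc1cccc2c(Br)cc(Br)c(O)c12 | intermediate
5 | 8-methoxy-4-(4,4,5,5-tetramethyl-1,3,2-dioxaborolan-2-yl)naphthalen-1-ol | COc1cccc2c(B3OC(C)(C)C(C)(C)O3)ccc(O)c12 | intermediate
6 | 2,4-bis(4-hydroxy-5-methoxynaphthalen-1-yl)-8-methoxynaphthalen-1-ol | COc1cccc2c(-c3cc(-c4ccc(O)c5c(OC)cccc45)c4cccc(OC)c4c3O)ccc(O)c12 | target

**Step count**
Total steps: 4. Longest linear sequence: 3 (1 → 2 → 3 → 6; compound 4 is a one-step branch from 2).

**Steps most likely to fail, with fallbacks**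

Step 1 (the proposed new C–O step). Risks: C8–OMe reductive elimination may be slower than β-hydride loss from Rh–OMe or competing acetoxylation, and Cu(OAc)2 may oxidatively couple the electron-rich naphthols 1 and 2. The fallback uses known chemistry, sets out from 1 and comes back at 2. Compound 1 is O-methylated (MeI, K2CO3, acetone, reflux) to 1-methoxynaphthalene F1. Methoxy-directed peri-lithiation (t-BuLi, cyclohexane, rt) gives (8-methoxynaphthalen-1-yl)lithium F2. Quenching with B(OMe)3 at −78 °C gives lithium trimethoxy(8-methoxynaphthalen-1-yl)borate F3, which is oxidised in the same flask with H2O2/NaOH to 2.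

Step 4 (one-pot borylation and double coupling on unprotected naphthols). Risks: protodeboronation of the electron-rich boronate 5, slow oxidative addition at the naphtholate C2–Br of 4, and air oxidation of the product. The fallback sets out from 3 and 4 and comes back at 6. Both naphthols are capped as methoxymethyl ethers (MOMCl, i-Pr2NEt, CH2Cl2), giving 1-bromo-5-methoxy-4-(methoxymethoxy)naphthalene F4 and 2,4-dibromo-8-methoxy-1-(methoxymethoxy)naphthalene F5. F4 is borylated and isolated (B2pin2, PdCl2(dppf), KOAc, dioxane, 85 °C) as 2-[5-methoxy-4-(methoxymethoxy)naphthalen-1-yl]-4,4,5,5-tetramethyl-1,3,2-dioxaborolane F6. F5 and F6 (2.5 equiv) are coupled (Pd(OAc)2, SPhos, K3PO4, toluene/H2O, 100 °C) to 8-methoxy-1-(methoxymethoxy)-2,4-bis[5-methoxy-4-(methoxymethoxy)naphthalen-1-yl]naphthalene F7. HCl in MeOH then removes the three acetals to give 6.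

Step 3 (direct double bromination). Risks: a third bromine entering the methoxy ring, or mixtures of mono- and dibromide. The fallback sets out from 3 and comes back at 4, making the route linear through 3 instead of branching from 2. Because the para position of 3 is already blocked, one amine-catalysed ortho-bromination (NBS 1.05 equiv, i-Pr2NH 10 mol %, CH2Cl2, 0 °C) can only enter C2 of the naphthol ring. New compounds on its way: none F0.

**Further compounds**
F1 | step 1 | 1-methoxynaphthalene | COc1cccc2ccccc12
F2 | step 1 | (8-methoxynaphthalen-1-yl)lithium | [Li]c1cccc2cccc(OC)c12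
F3 | step 1 | lithium trimethoxy(8-methoxynaphthalen-1-yl)borate | [Li+].CO[B-](OC)(OC)c1cccc2cccc(OC)c12
F4 | step 4 | 1-bromo-5-methoxy-4-(methoxymethoxy)naphthalene | COCOc1ccc(Br)c2cccc(OC)c12
F5 | step 4 | 2,4-dibromo-8-methoxy-1-(methoxymethoxy)naphthalene | COCOc1c(Br)cc(Br)c2cccc(OC)c12
F6 | step 4 | 2-[5-methoxy-4-(methoxymethoxy)naphthalen-1-yl]-4,4,5,5-tetramethyl-1,3,2-dioxaborolane | COCOc1ccc(B3OC(C)(C)C(C)(C)O3)c2cccc(OC)c12
F7 | step 4 | 8-methoxy-1-(methoxymethoxy)-2,4-bis[5-methoxy-4-(methoxymethoxy)naphthalen-1-yl]naphthalene | COCOc1c(-c2ccc(OCOC)c3c(OC)cccc23)cc(-c2ccc(OCOC)c3c(OC)cccc23)c2cccc(OC)c12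
F0 | step 3 | none | none
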